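| flask | starting material | partner | protic impurity | remark | time |
|---|---|---|---|---|---|
| west | 0.50 M | 1.8 M | 0.20 M | run made earlier |  |
| south-east | 0.75 M | 1.8 M | 0.20 M | run made earlier |  |
| winter | 1.0 M | 1.80 M | 0.200 M |  | 12 h |
| summer | 1.0 M | 1.80 M | 0.200 M |  | 30 h |
| midnight | 1.0 M | 1.80 M | 0.200 M |  | 75 h |

| run | time / h | starting material / % | target / % | over-reaction product / % |
|---|---|---|---|---|
| west | 0.417 | 86.3 | 13.5 | 0.7 |
| west | 1.00 | 70.0 | 26.9 | 0 |
| west | 2.00 | 48.5 | 44.5 | 0.4 |
| west | 3.00 | 35.4 | 55.1 | 1.8 |
| west | 4.00 | 26.8 | 62.1 | 2.0 |
| west | 6.00 | 13.2 | 70.4 | 3.9 |
| west | 8.00 | 7.8 | 73.7 | 6.8 |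
| south-east | 1.00 | 70.6 | 26.8 | 0 |
| south-east | 2.00 | 47.4 | 43.0 | 2.5 |
| south-east | 3.00 | 37.7 | 53.0 | 1.3 |
| south-east | 4.00 | 29.1 | 59.8 | 2.1 |
| south-east | 5.00 | 21.6 | 65.8 | 3.0 |
| south-east | 6.00 | 15.4 | 70.6 | 4.2 |
| south-east | 8.00 | 10.1 | 71.8 | 5.3 |

(scatter of a reading: 1 percentage point)



- which of these there is most of at the end, counted by the starting material in it, winter (target / starting material / over-reaction product)
- which of these there is most of at the end, counted by the starting material in it, summer (target / starting material / over-reaction product)
- which of these there is most of at the end, counted by the starting material in it, midnight (target / starting material / over-reaction product)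
- final amount of the leader among these, as a percentage of the starting material charged, in winter
- final amount of the leader among these, as a percentage of the starting material charged, in summer
- final amount of the leader among these, as a percentage of the starting material charged, in midnight

1. At early times the west and south-east runs went alike: at 2.00 h I read 48.5% and 47.4% of the charge as starting material. I therefore carried percentages of the charge across loadings.

2. The last readings gave a ceiling. Of the converted starting material, the two runs together held 86.5% as target plus over-reaction product. I took this as the selectivity of the conversion.

3. Over-reaction product stood at 6.8% and 5.3% after 8.00 h, and I took target's mean over that time as about its readings at 3.00 h, 55.1% and 53.0%. Product divided by that target and by the time gave the ageing constant, the fraction of target passing on per hour: 0.0140 h⁻¹.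

4. This constant times the time is the ageing number N, the flask's time measured in lifetimes of target. At the early end I let target follow conversion. At the late end, with conversion taken as complete, I took target as the ceiling times exp(−N) and over-reaction product as the remainder of the ceiling, so the two cross at N = 0.693.

5. N was 0.168 for winter, 0.420 for summer and 1.05 for midnight. Winter's and summer's N are less than the crossing value, so I reckoned target to lead there, at 73.1% in winter and 56.8% in summer. Midnight's N is greater than the crossing value, so I expected over-reaction product to lead there with 56.2%.

6. I tested this on the west run at 8.00 h. The rule gave 77.3%, more than the 73.7% read, with 7.8% still starting material. One number was not enough while starting material stood, so my winter figure may be high.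

7. The forecast named target in each flask, with 75%, 69% and 52%. It held that “Target then decays at about 0.007” per hour, where I had 0.0140 h⁻¹.

The flasks gave target at 71.6% in winter and target at 58.7% in summer. At midnight over-reaction product led with 53.1%, against target at 31.5%.

    starting material + partner ⇌ target + by-product (K = 27.0, k = 0.00310 L mol⁻¹ min⁻¹)
    target → over-reaction product (k = 2.30 × 10⁻⁴ min⁻¹)
    starting material + protic impurity → quenched substrate (k = 0.00460 L mol⁻¹ min⁻¹)

The half-life of target by its passing into over-reaction product alone, 50 h, is longer than winter's 12 h and shorter than midnight's 75 h. Midnight, at N = 1.05, was the flask where over-reaction product led. Now take winter read at 3.0 h: N is 0.0420, and with 38.9% still starting material, the ceiling on the converted part, aged by N, gives 50.7% target. At that reading winter holds 51.7% target and 1.31% over-reaction product.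

The earlier runs and the new flask come from a simulation with made-up constants, noise included.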